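A direct plan would build rings A and B first and close ring C last at the O1–C8a bond.
It would join the SEM-protected ketol A1 (from 2,4'-dihydroxyacetophenone and prenyl bromide) by a lithium aldol to the bis-TBS, mono-SEM aldehyde A2 (from 2,4,5-trihydroxybenzaldehyde).
The adduct would be oxidised to the 1,3-diketone and desilylated to hydroquinone A3; anodic oxidation to an acylquinone and addition of the enol oxygen to C8a would give the 5,8-quinol flavone A4, then 8-O-methylation and SEM removal.
Weak point 1, the protecting-group run-up: a mono-SEM protection of one of three phenols that rests on small acidity differences, then TBS on, TBS off and SEM off, none of which builds a skeletal bond.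
Weak point 2, the anodic oxidation/oxa-Michael closure of ring C: it has no precedent for a 4-pyranone, passes through a 2-alkoxy-1,3-diketone acylquinone open to retro-Claisen cleavage and over-oxidation, and carries the whole route.
Weak point 3, the end game: mono-methylation of an air-sensitive 5,8-quinol, then fluoride cleavage of two SEM ethers at 60 °C on the finished, base-sensitive flavonol.

**Retrosynthetic overview**
The 3-hydroxy-4-pyranone of kojic acid is taken as ring C: its ring oxygen is O1, its enol oxygen is O3, its carbonyl is C4, and its side-chain carbon is C8, already bonded to C8a beside O1 and carrying the oxygen of the 8-OMe.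
Ring B is attached at C2 by Suzuki coupling; ring A is built last from three added carbons, C7 from CO2 (bond C7–C8) and C6/C5 from Meldrum's acid, and closed at C4a–C5 by electrocyclisation of an acylketene.
This is the Claisen folding of a 3,5,7-tricarbonyl chain as in the biosynthesis of ring A, with the C8a carbonyl locked as the pyranone enol ether.
Ring order: C (bought), B attached, A closed. Because O1–C8a and C8–OMe exist before ring A does, the 6-OMe/8-OMe question, the quinol oxidation level, any selective methylation and all phenol protection of ring A disappear; one silyl group (on O3) is used.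

Key step: step 7

Remark: chlorokojic acid and 4-hydroxyphenylboronic acid pinacol ester are taken as commercial. The target is achiral; the one stereocentre that appears on the way (C8 of acid 10, racemic) is erased when ring A aromatises.

**Step 1**
Reactants: 1 4-hydroxyphenylboronic acid pinacol ester [4-(4,4,5,5-tetramethyl-1,3,2-dioxaborolan-2-yl)phenol]; 2 prenyl bromide (1-bromo-3-methylbut-2-ene)
Product: 3 2-[4-(3-methylbut-2-enyloxy)phenyl]-4,4,5,5-tetramethyl-1,3,2-dioxaborolane
Conditions: K2CO3 (1.5 equiv), acetone, 45 °C
Reagents that add atoms: none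
Why: Williamson ether synthesis, in which carbonate ionises the phenol and the phenoxide displaces bromide at the primary allylic carbon (SN2), the pinacol boronate being inert to these anhydrous conditions.

**Step 2**
Reactants: 4 chlorokojic acid [2-(chloromethyl)-5-hydroxy-4H-pyran-4-one]
Product: 5 5-hydroxy-2-(methoxymethyl)-4H-pyran-4-one
Conditions: NaOMe (3 equiv), MeOH, 0 °C to 50 °C; AcOH to pH 5
Reagents that add atoms: sodium methoxide, C[O-].[Na+]
Why: Williamson-type substitution at the activated chloromethyl group, in which methoxide in methanol, in large excess over the delocalised and weakly nucleophilic kojate anion, should displace chloride while the anionic pyranone resists conjugate attack and ring opening.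

**Step 3**
Reactants: 5 5-hydroxy-2-(methoxymethyl)-4H-pyran-4-one
Product: 6 2-bromo-3-hydroxy-6-(methoxymethyl)-4H-pyran-4-one
Conditions: NBS (1.0 equiv), MeCN, 0 °C to rt, dark
Reagents that add atoms: N-bromosuccinimide, O=C1CCC(=O)N1Br
Why: Electrophilic bromination of the enol, which in kojic acid derivatives goes to the ring carbon between O1 and the enolic hydroxyl, the carbon that becomes C2 of the flavone.

**Step 4**
Reactants: 6 2-bromo-3-hydroxy-6-(methoxymethyl)-4H-pyran-4-one
Product: 7 2-bromo-6-(methoxymethyl)-3-(triisopropylsilyloxy)-4H-pyran-4-one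
Conditions: TIPSOTf (1.2 equiv), 2,6-lutidine (1.5 equiv), CH2Cl2, 0 °C
Reagents that add atoms: triisopropylsilyl triflate, CC(C)[Si](OS(=O)(=O)C(F)(F)F)(C(C)C)C(C)C
Why: Silyl ether formation with a silyl triflate and a hindered pyridine base, chosen because the acidic, flanked enol is a poor nucleophile and because the triisopropylsilyl group should survive aqueous phosphate, LiN(SiMe3)2 and 95 °C yet leave with buffered fluoride.

**Step 5**
Reactants: 7 2-bromo-6-(methoxymethyl)-3-(triisopropylsilyloxy)-4H-pyran-4-one; 3 2-[4-(3-methylbut-2-enyloxy)phenyl]-4,4,5,5-tetramethyl-1,3,2-dioxaborolane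
Product: 8 6-(methoxymethyl)-2-[4-(3-methylbut-2-enyloxy)phenyl]-3-(triisopropylsilyloxy)-4H-pyran-4-one
Conditions: Pd(OAc)2 (3 mol %), SPhos (6 mol %), K3PO4 (2 equiv), PhMe/H2O 10:1, 60 °C, Ar
Reagents that add atoms: none
Why: Suzuki–Miyaura cross-coupling, in which the C–Br bond of the β-bromo-β-alkoxy enone adds readily to zerovalent palladium formed in situ from Pd(OAc)2, the bulky biarylphosphine allows coupling beside the silyloxy group, and at 60 °C the silyl ether and the sluggishly ionising prenyl ether should stay intact.

**Step 6**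
Reactants: 8 6-(methoxymethyl)-2-[4-(3-methylbut-2-enyloxy)phenyl]-3-(triisopropylsilyloxy)-4H-pyran-4-one
Product: 10 2-methoxy-2-{4-oxo-6-[4-(3-methylbut-2-enyloxy)phenyl]-5-(triisopropylsilyloxy)-4H-pyran-2-yl}acetic acid (racemic), via lithium dienolate 9 (not isolated)
Conditions: LiN(SiMe3)2 (LiHMDS, 1.3 equiv), THF, −78 °C; dry CO2, −78 to −30 °C; cold 0.5 M HCl to pH 3, EtOAc, no warming, crude acid used at once
Reagents that add atoms: carbon dioxide, O=C=O
Why: Vinylogous enolate carboxylation, in which the amide base removes a proton from the CH2OMe group (γ to the C4 carbonyl) to give extended dienolate 9, which takes up CO2 at the γ-carbon because only γ-attack restores the pyranone, forming the C7–C8 bond; the new C8 stereocentre is racemic and is erased in step 7.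

**Step 7**
Reactants: 10 2-methoxy-2-{4-oxo-6-[4-(3-methylbut-2-enyloxy)phenyl]-5-(triisopropylsilyloxy)-4H-pyran-2-yl}acetic acid; 11 Meldrum's acid (2,2-dimethyl-1,3-dioxane-4,6-dione)
Product: 14 5,7-dihydroxy-8-methoxy-4'-(3-methylbut-2-enyloxy)-3-(triisopropylsilyloxy)flavone, via acyl Meldrum's acid 12 (not isolated), via acylketene 13 (not isolated)
Conditions: 11 (1.1 equiv), DCC (1.1 equiv), DMAP (1.5 equiv), CH2Cl2, −10 °C to rt; filtration, cold aq KHSO4 wash, solvent switch; dry PhMe (5 mM), 95 °C, Ar
Reagents that add atoms: none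
Why: Proposed new method: DCC/DMAP C-acylation of Meldrum's acid by 10 gives 12, which on heating loses acetone and CO2 to acylketene 13; enolisation of the C7 ketone towards C8 gives the dienylketene O=C5=C6H–C7(OH)=C8(OMe)–C8a=C4a, whose electrocyclisation forms the C4a–C5 bond, and tautomerisation of the cyclohexadienone aromatises ring A with the 5- and 7-hydroxyls free. The closest known reaction types are the generation of acylketenes from acyl Meldrum's acids (β-keto ester synthesis) and the dienylketene electrocyclisation that ends the Danheiser and Moore benzannulations, including closures onto an aromatic C=C bond to give naphthols; fusing a phloroglucinol-type ring onto a 4-pyranone in this way is what is new. Ring A closes by a thermal six-electron disrotatory electrocyclisation, equivalent to an intramolecular C-acylation of the pyranone carbon C4a by the ketene; no stereocentre is created and the racemic C8 centre of 10 becomes sp2. Regiochemistry needs no control, since C8 with its methoxy group was bonded to C8a beside O1 before the ring existed, so only the 8-methoxy isomer can form. Chemoselectivity requires the ketene to react within the molecule: C4a is the only nucleophilic site that gives a six-membered ring (attack by the C7 enol oxygen would give a four-membered ring and the C4 carbonyl cannot be reached), while high dilution and dry toluene hold back dimerisation and hydration. The neutral medium at 95 °C should spare the silyl ether and the prenyl aryl ether, whose Claisen rearrangement needs far higher temperature.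

**Step 8**
Reactants: 14 5,7-dihydroxy-8-methoxy-4'-(3-methylbut-2-enyloxy)-3-(triisopropylsilyloxy)flavone
Product: 15 3,5,7-trihydroxy-8-methoxy-4'-prenyloxyflavone
Conditions: Bu4NF (1.2 equiv), AcOH (1.5 equiv), THF, 0 °C, Ar; pH 6 buffer work-up
Reagents that add atoms: none
Why: Fluoride-induced desilylation, in which the silyl ether of the acidic 3-hydroxyl is cleaved within minutes at 0 °C, the acetic acid buffer keeps the polyphenol protonated and away from autoxidation, and the prenyl ether and the 8-OMe are inert to fluoride.

**Compound list**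
1 | 4-hydroxyphenylboronic acid pinacol ester | CC1(C)OB(OC1(C)C)c1ccc(O)cc1 | starting material
2 | prenyl bromide (1-bromo-3-methylbut-2-ene) | CC(C)=CCBr | starting material
3 | 2-[4-(3-methylbut-2-enyloxy)phenyl]-4,4,5,5-tetramethyl-1,3,2-dioxaborolane | CC(C)=CCOc1ccc(cc1)B1OC(C)(C)C(C)(C)O1 | intermediate
4 | chlorokojic acid [2-(chloromethyl)-5-hydroxy-4H-pyran-4-one] | ClCc1cc(=O)c(O)co1 | starting material
5 | 5-hydroxy-2-(methoxymethyl)-4H-pyran-4-one | COCc1cc(=O)c(O)co1 | intermediate
6 | 2-bromo-3-hydroxy-6-(methoxymethyl)-4H-pyran-4-one | COCc1cc(=O)c(O)c(Br)o1 | intermediate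
7 | 2-bromo-6-(methoxymethyl)-3-(triisopropylsilyloxy)-4H-pyran-4-one | COCc1cc(=O)c(O[Si](C(C)C)(C(C)C)C(C)C)c(Br)o1 | intermediate
8 | 6-(methoxymethyl)-2-[4-(3-methylbut-2-enyloxy)phenyl]-3-(triisopropylsilyloxy)-4H-pyran-4-one | COCc1cc(=O)c(O[Si](C(C)C)(C(C)C)C(C)C)c(-c2ccc(OCC=C(C)C)cc2)o1 | intermediate
9 | lithium dienolate of 8 [lithium 2-(methoxymethylene)-2H-pyran-4-olate, not isolated] | COC=C1C=C(O[Li])C(O[Si](C(C)C)(C(C)C)C(C)C)=C(c2ccc(OCC=C(C)C)cc2)O1 | intermediate
10 | 2-methoxy-2-{4-oxo-6-[4-(3-methylbut-2-enyloxy)phenyl]-5-(triisopropylsilyloxy)-4H-pyran-2-yl}acetic acid, racemic | COC(C(=O)O)c1cc(=O)c(O[Si](C(C)C)(C(C)C)C(C)C)c(-c2ccc(OCC=C(C)C)cc2)o1 | intermediate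
11 | Meldrum's acid (2,2-dimethyl-1,3-dioxane-4,6-dione) | CC1(C)OC(=O)CC(=O)O1 | starting material
12 | acyl Meldrum's acid of 10 (enol form, racemic, not isolated) | COC(C(O)=C1C(=O)OC(C)(C)OC1=O)c1cc(=O)c(O[Si](C(C)C)(C(C)C)C(C)C)c(-c2ccc(OCC=C(C)C)cc2)o1 | intermediate
13 | acylketene, 4-methoxy-4-(pyranonyl)buta-1-ene-1,3-dione (racemic, not isolated) | COC(C(=O)C=C=O)c1cc(=O)c(O[Si](C(C)C)(C(C)C)C(C)C)c(-c2ccc(OCC=C(C)C)cc2)o1 | intermediate
14 | 5,7-dihydroxy-8-methoxy-4'-(3-methylbut-2-enyloxy)-3-(triisopropylsilyloxy)flavone | COc1c(O)cc(O)c2c(=O)c(O[Si](C(C)C)(C(C)C)C(C)C)c(-c3ccc(OCC=C(C)C)cc3)oc12 | intermediate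
15 | 3,5,7-trihydroxy-8-methoxy-4'-prenyloxyflavone (achiral) | COc1c(O)cc(O)c2c(=O)c(O)c(-c3ccc(OCC=C(C)C)cc3)oc12 | target

Total step count: 8. Longest linear sequence: 7 (steps 2 to 8).

**Steps most likely to fail**

1. Step 7 (proposed new method). The acylketene may be consumed by dimerisation or by traces of water (followed by decarboxylation to a methyl ketone) faster than it enolises and cyclises onto C4a, or the acid may decarboxylate during activation. Fallback, setting out from 10 and returning at 14: the acid would be activated with carbonyldiimidazole to the acyl imidazolide F1 and homologated with Mg(O2CCH2CO2Me)2 (Masamune–Brooks decarboxylative Claisen) to the β-keto ester methyl 4-methoxy-3-oxo-4-(pyranonyl)butanoate F2. LiN(SiMe3)2 (2.2 equiv, THF, −78 to 0 °C) would then close ring A by intramolecular Claisen (Dieckmann-type) condensation of the dienolate carbon C4a on the ester. This is the base-mediated cyclisation of 3,5,7-tricarbonyl esters to acylphloroglucinols, and it gives 14 after loss of methanol and enolisation.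

2. Step 6. The free acid is a vinylogous β-keto acid and may lose CO2 during acidic work-up, and the dienolate may be carboxylated on oxygen or be quenched by proton transfer. Fallback, setting out from 8 and returning at 14: dienolate 9 would be trapped with Me3SiCl as the silyl dienol ether F3. F3 would be C-acylated at C8 with methyl malonyl chloride (methyl 3-chloro-3-oxopropanoate) in CH2Cl2 at −78 °C without base, a Mukaiyama-type vinylogous acylation as in the reaction of silyl enol ethers with malonyl chlorides. This gives β-keto ester F2 with no free acid on the way, and F2 would be cyclised to 14 by the Claisen condensation described above.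

3. Step 5. Aqueous base may cleave the silyl ether or protodeboronate 3, the bulky silyloxy group may slow transmetalation, and zerovalent palladium may slowly ionise the prenyl ether. Fallback, setting out from 7 and returning at 8: the polarity of the coupling would be inverted and water and base left out. Bromine–magnesium exchange on 7 (iPrMgCl·LiCl, THF, −40 °C) and transmetalation with ZnCl2 would give the pyranonylzinc chloride F4. Negishi coupling (Pd(OAc)2/SPhos, THF, rt) with 1-iodo-4-(3-methylbut-2-enyloxy)benzene F5, made from 4-iodophenol and 2 with K2CO3, would give 8.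

**Further compounds**
F1 | step 7 | acyl imidazolide of acid 10 (racemic) | COC(C(=O)n1ccnc1)c1cc(=O)c(O[Si](C(C)C)(C(C)C)C(C)C)c(-c2ccc(OCC=C(C)C)cc2)o1
F2 | step 7 | methyl 4-methoxy-3-oxo-4-{4-oxo-6-[4-(3-methylbut-2-enyloxy)phenyl]-5-(triisopropylsilyloxy)-4H-pyran-2-yl}butanoate (racemic) | COC(C(=O)CC(=O)OC)c1cc(=O)c(O[Si](C(C)C)(C(C)C)C(C)C)c(-c2ccc(OCC=C(C)C)cc2)o1
F3 | step 6 | 2-(methoxymethylene)-6-[4-(3-methylbut-2-enyloxy)phenyl]-5-(triisopropylsilyloxy)-4-(trimethylsilyloxy)-2H-pyran | COC=C1C=C(O[Si](C)(C)C)C(O[Si](C(C)C)(C(C)C)C(C)C)=C(c2ccc(OCC=C(C)C)cc2)O1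
F4 | step 5 | [6-(methoxymethyl)-4-oxo-3-(triisopropylsilyloxy)-4H-pyran-2-yl]zinc chloride | COCc1cc(=O)c(O[Si](C(C)C)(C(C)C)C(C)C)c([Zn]Cl)o1
F5 | step 5 | 1-iodo-4-(3-methylbut-2-enyloxy)benzene | CC(C)=CCOc1ccc(I)cc1
A1 | direct plan | 1-[4-(3-methylbut-2-enyloxy)phenyl]-2-(SEM-oxy)ethanone | O=C(COCOCC[Si](C)(C)C)c1ccc(OCC=C(C)C)cc1
A2 | direct plan | 2,5-bis(TBS-oxy)-4-(SEM-oxy)benzaldehyde | O=Cc1cc(O[Si](C)(C)C(C)(C)C)c(OCOCC[Si](C)(C)C)cc1O[Si](C)(C)C(C)(C)C
A3 | direct plan | 1-[2,5-dihydroxy-4-(SEM-oxy)phenyl]-3-(4-prenyloxyphenyl)-2-(SEM-oxy)propane-1,3-dione (racemic) | O=C(c1cc(O)c(OCOCC[Si](C)(C)C)cc1O)C(OCOCC[Si](C)(C)C)C(=O)c1ccc(OCC=C(C)C)cc1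
A4 | direct plan | 5,8-dihydroxy-3,7-bis(SEM-oxy)-4'-prenyloxyflavone | Oc1c(OCOCC[Si](C)(C)C)cc(O)c2c(=O)c(OCOCC[Si](C)(C)C)c(-c3ccc(OCC=C(C)C)cc3)oc12
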